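**Assumption:** locants C1–C15 and α/β follow dictyol numbering of the target (C1/C5 ring fusion, C6 and C9 carbinols, C7 side-chain carbon, C10 methylidene carbon, C11–C15 side chain; α is the face of H-1). The target is then (1R,5S,6R,7S,9R,11R,12S), with 1α-H, 5β-H, 6β-OH, 7β side chain and 9α-OH.

**Retrosynthetic overview**
1. Target ⇐ desilylation ⇐ C3=C4 olefin with 5β-H, made by reductive 1,3-transposition of a cyclopentenone tosylhydrazone (the ketone is traceless) ⇐ allylic oxidation at C9.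
2. Bicyclic enone ⇐ carbonylative [2+2+1] of an acyclic dienyne with CO: the C1–C5, C2–C3 and C3–C4 bonds form together, so the five- and seven-membered rings close in the same operation.
3. Dienyne ⇐ B-alkyl Suzuki coupling with chloroprene ⇐ [2,3]-Wittig rearrangement of an allyl 2-butynyl ether (sets C6 and C7 from C11).
4. Ether ⇐ cross-metathesis and etherification ⇐ anti-crotylboration (sets C11/C12) of (E)-4-hydroxy-4-methylpent-2-enal ⇐ cross-metathesis of 2-methylbut-3-en-2-ol with crotonaldehyde.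
5. Ring order: no ring until the [2+2+1] step, then both rings at once.

**Route**

Step 1
Reactants: 1 2-methylbut-3-en-2-ol; 2 (E)-but-2-enal
Product: 3 (E)-4-hydroxy-4-methylpent-2-enal
Conditions: second-generation Hoveyda–Grubbs catalyst RuCl2(H2IMes)(=CH-C6H4-2-OiPr) (2.5 mol %), 2 (4 equiv), CH2Cl2, 40 °C
Reagents that add atoms: none
Why: Olefin cross-metathesis of a tertiary allylic alcohol with excess enal gives the E-enal under thermodynamic control (propene leaves) and creates no stereocentre.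

Step 2
Reactants: 3 (E)-4-hydroxy-4-methylpent-2-enal; 4 (E)-crotylboronic acid pinacol ester
Product: 6 (3E,5S,6R)-2,6-dimethylocta-3,7-diene-2,5-diol, via O-pinacolboryl ester 5 (not isolated)
Conditions: (R)-TRIP [(R)-3,3′-bis(2,4,6-triisopropylphenyl)-1,1′-binaphthyl-2,2′-diyl hydrogen phosphate] (5 mol %), 4 Å MS, toluene, −30 °C; aqueous work-up
Reagents that add atoms: none
Why: Chiral phosphoric acid-catalysed crotylboration through a chair (Zimmerman–Traxler) transition state: the E-crotyl geometry gives the anti C11-methyl/C12-hydroxyl pair and the (R)-catalyst selects the aldehyde face that gives (11R,12S), the free tertiary alcohol being tolerated.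

Step 3
Reactants: 6 (3E,5S,6R)-2,6-dimethylocta-3,7-diene-2,5-diol
Product: 7 (3E,5S,6R)-2,6-dimethyl-2,5-bis(triethylsilyloxy)octa-3,7-diene
Conditions: TESOTf (2.5 equiv), 2,6-lutidine, CH2Cl2, −78 → 0 °C
Reagents that add atoms: triethylsilyl trifluoromethanesulfonate, CC[Si](CC)(CC)OS(=O)(=O)C(F)(F)F
Why: Silyl triflate silylation caps both the secondary and the tertiary alcohol so that the basic steps 5 and 6 meet no free hydroxyl and C12 can later be unveiled selectively.

Step 4
Reactants: 7 (3E,5S,6R)-2,6-dimethyl-2,5-bis(triethylsilyloxy)octa-3,7-diene; 8 (Z)-but-2-ene-1,4-diol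
Product: 9 (2E,4R,5S,6E)-4,8-dimethyl-5,8-bis(triethylsilyloxy)nona-2,6-dien-1-ol
Conditions: second-generation Hoveyda–Grubbs catalyst RuCl2(H2IMes)(=CH-C6H4-2-OiPr) (5 mol %), 8 (4 equiv), CH2Cl2/THF, 40 °C
Reagents that add atoms: none
Why: Olefin cross-metathesis at the only monosubstituted alkene with excess diol gives the E-allylic alcohol under thermodynamic control while the 1,2-disubstituted alkene next to the quaternary carbon is too hindered to react.

Step 5
Reactants: 9 (2E,4R,5S,6E)-4,8-dimethyl-5,8-bis(triethylsilyloxy)nona-2,6-dien-1-ol; 10 1-bromobut-2-yne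
Product: 12 (2E,4R,5S,6E)-1-(but-2-yn-1-yloxy)-4,8-dimethyl-5,8-bis(triethylsilyloxy)nona-2,6-diene, via sodium alkoxide 11 (not isolated)
Conditions: NaH, THF, 0 °C; then 10, Bu4NI (cat.), 0 °C → rt
Reagents that add atoms: none
Why: Williamson etherification of the primary allylic alkoxide with the reactive propargylic bromide installs the carbanion-stabilising 2-butynyl group for the sigmatropic step.

Step 6
Reactants: 12 (2E,4R,5S,6E)-1-(but-2-yn-1-yloxy)-4,8-dimethyl-5,8-bis(triethylsilyloxy)nona-2,6-diene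
Product: 15 (4R,5S,6R,7S,8E)-4-(tert-butyldimethylsilyloxy)-5-ethenyl-6,10-dimethyl-7,10-bis(triethylsilyloxy)undec-8-en-2-yne, via α-lithio ether 13 (not isolated), via lithium alkoxide 14 (not isolated)
Conditions: n-BuLi (1.3 equiv), THF, −78 °C; then TBSOTf, −78 → 0 °C
Reagents that add atoms: tert-butyldimethylsilyl trifluoromethanesulfonate, CC(C)(C)[Si](C)(C)OS(=O)(=O)C(F)(F)F
Why: [2,3]-Wittig rearrangement of the propargylic carbanion through a five-membered envelope transition state: the E-alkene gives the anti C6–O/C7–C11 arrangement, and C7 is formed anti to the C12 branch with H-11 eclipsing the alkene (allylic-strain model), which together give (6R,7S) before the alkoxide is trapped as its TBS ether.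

Step 7
Reactants: 15 (4R,5S,6R,7S,8E)-4-(tert-butyldimethylsilyloxy)-5-ethenyl-6,10-dimethyl-7,10-bis(triethylsilyloxy)undec-8-en-2-yne; 16 2-chlorobuta-1,3-diene (chloroprene)
Product: 18 (4R,5S,6R,7S,8E)-4-(tert-butyldimethylsilyloxy)-6,10-dimethyl-5-(3-methylidenepent-4-en-1-yl)-7,10-bis(triethylsilyloxy)undec-8-en-2-yne, via B-alkyl-9-BBN 17 (not isolated)
Conditions: 9-BBN, THF, 0 °C → rt; then 16 (3 equiv), Pd(OAc)2 (5 mol %), SPhos (10 mol %), aq K3PO4, 40 °C
Reagents that add atoms: none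
Why: 9-BBN hydroborates only the terminal vinyl group (anti-Markovnikov) and the B-alkyl Suzuki–Miyaura coupling with the vinylic chloride attaches the 2-substituted butadiene without touching any stereocentre.

Step 8
Reactants: 18 (4R,5S,6R,7S,8E)-4-(tert-butyldimethylsilyloxy)-6,10-dimethyl-5-(3-methylidenepent-4-en-1-yl)-7,10-bis(triethylsilyloxy)undec-8-en-2-yne
Product: 19 bicyclic enone (C3 ketone, C4=C5, C10 methylidene, 1α-H, 6β-OTBS, 7β side chain carrying 12-OTES and 15-OTES)
Conditions: [RhCl(CO)2]2 (5 mol %), CO (1 atm), ClCH2CH2Cl (0.01 M), 80 °C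
Reagents that add atoms: carbon monoxide, [C-]#[O+]
Why: Proposed new method: rhodium-catalysed carbonylative [2+2+1] (Pauson–Khand-type) cyclisation in which the alkyne, the terminal vinyl arm of the 2-substituted diene and CO combine, so that the C1–C5, C2–C3 and C3–C4 bonds and with them the cyclopentenone and the cycloheptane form in one operation; oxidative cyclisation on monovalent rhodium is expected to place H-1 anti to the pseudo-axial 6β-silyloxy group (H-6 lies in the enone plane to avoid allylic 1,3-strain with the C4 methyl, side chain equatorial in a twist-chair), and the closest known reactions are the rhodium-catalysed dienyl Pauson–Khand reaction and rhodium-catalysed allenic Pauson–Khand closures of bicyclo[5.3.0]decadienones.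

Step 9
Reactants: 19 bicyclic enone (6-OTBS, 12,15-di-OTES)
Product: 20 bicyclic enone 12,15-diol (6-OTBS retained)
Conditions: PPTS (0.2 equiv), MeOH/CH2Cl2, 0 °C → rt
Reagents that add atoms: none
Why: Mild acid-catalysed methanolysis (transsilylation to methanol) removes the two TES ethers while the hindered secondary TBS ether at C6 survives.

Step 10
Reactants: 20 bicyclic enone 12,15-diol
Product: 21 bicyclic enone 12-acetate (15-OH free, 6-OTBS)
Conditions: Ac2O (1.5 equiv), pyridine, DMAP (5 mol %), CH2Cl2, 0 °C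
Reagents that add atoms: acetic anhydride, CC(=O)OC(C)=O
Why: DMAP-catalysed acylation is selective for the secondary C12 alcohol because the tertiary C15 alcohol reacts far more slowly and C6 is silylated.

Step 11
Reactants: 21 bicyclic enone 12-acetate
Product: 22 9α-hydroxy bicyclic enone (12-OAc, 15-OH, 6-OTBS)
Conditions: SeO2 (30 mol %), t-BuOOH (2 equiv), CH2Cl2, 0 °C → rt
Reagents that add atoms: tert-butyl hydroperoxide, CC(C)(C)OO
Why: Riley allylic oxidation (ene reaction then [2,3]-sigmatropic shift of the allylseleninic acid) of the exocyclic methylene (the enone alkene is electron-poor and the side-chain alkene has only an acetoxy-bearing allylic C–H), at the C9 methylene in preference to the C1 methine, with oxygen delivered to the α-face of C9 anti to the C1–C2 bond and the β side chain.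

Step 12
Reactants: 22 9α-hydroxy bicyclic enone
Product: 23 C3 tosylhydrazone of 22 (C=N geometry not assigned)
Conditions: TsNHNH2 (1.3 equiv), EtOH, 50 °C
Reagents that add atoms: 4-methylbenzenesulfonohydrazide, Cc1ccc(cc1)S(=O)(=O)NN
Why: Condensation of the cyclopentenone carbonyl, the only ketone present, with tosylhydrazide gives the α,β-unsaturated tosylhydrazone needed for the reductive transposition.

Step 13
Reactants: 23 C3 tosylhydrazone of 22
Product: 26 6-O-TBS ether of the target (C3=C4 olefin; 1α-H; 5β-H), via N-boryl tosylhydrazine 24 (not isolated), via allylic diazene 25 (not isolated)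
Conditions: catecholborane (excess), CHCl3, 0 °C; then NaOAc·3H2O, reflux
Reagents that add atoms: none
Why: Kabalka reductive 1,3-transposition: catecholborane adds hydride to C3 from the α-face (anti to the C1–C10 bond), acetate-induced loss of sulfinate gives the 3β-allylic diazene, and its suprafacial retro-ene loss of N2 delivers hydrogen to C5 on the β-face while moving the double bond to C3=C4, which sets the trans ring fusion and removes the carbonyl.

Step 14
Reactants: 26 6-O-TBS ether of the target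
Product: 27 target, (1R,5S,6R,7S,9R,11R,12S)-12-acetate 6β,9α,15-triol (CNP0213969.2)
Conditions: HF·pyridine, pyridine, THF, 0 °C → rt
Reagents that add atoms: none
Why: Fluoride-mediated desilylation (buffered HF·pyridine) frees the hindered C6 hydroxyl without acyl migration or ionisation of the allylic alcohols and gives the target.

**Compound list**

1 | 2-methylbut-3-en-2-ol | C=CC(C)(C)O | starting material
2 | (E)-but-2-enal (crotonaldehyde) | C/C=C/C=O | starting material
3 | (E)-4-hydroxy-4-methylpent-2-enal | O=C/C=C/C(C)(C)O | intermediate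
4 | (E)-crotylboronic acid pinacol ester | C/C=C/CB1OC(C)(C)C(C)(C)O1 | starting material
5 | O-pinacolboryl ester of 6 (boron on the C5 oxygen) | C=C[C@@H](C)[C@H](/C=C/C(C)(C)O)OB1OC(C)(C)C(C)(C)O1 | intermediate
6 | (3E,5S,6R)-2,6-dimethylocta-3,7-diene-2,5-diol | C=C[C@@H](C)[C@H](/C=C/C(C)(C)O)O | intermediate
7 | (3E,5S,6R)-2,6-dimethyl-2,5-bis(triethylsilyloxy)octa-3,7-diene | C=C[C@@H](C)[C@H](/C=C/C(C)(C)O[Si](CC)(CC)CC)O[Si](CC)(CC)CC | intermediate
8 | (Z)-but-2-ene-1,4-diol | OC/C=C\CO | starting material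
9 | (2E,4R,5S,6E)-4,8-dimethyl-5,8-bis(triethylsilyloxy)nona-2,6-dien-1-ol | OC/C=C/[C@@H](C)[C@H](/C=C/C(C)(C)O[Si](CC)(CC)CC)O[Si](CC)(CC)CC | intermediate
10 | 1-bromobut-2-yne | CC#CCBr | starting material
11 | sodium alkoxide of 9 | [Na+].[O-]C/C=C/[C@@H](C)[C@H](/C=C/C(C)(C)O[Si](CC)(CC)CC)O[Si](CC)(CC)CC | intermediate
12 | (2E,4R,5S,6E)-1-(but-2-yn-1-yloxy)-4,8-dimethyl-5,8-bis(triethylsilyloxy)nona-2,6-diene | CC#CCOC/C=C/[C@@H](C)[C@H](/C=C/C(C)(C)O[Si](CC)(CC)CC)O[Si](CC)(CC)CC | intermediate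
13 | α-lithio ether (12 lithiated at the propargylic OCH2) | [Li+].CC#C[CH-]OC/C=C/[C@@H](C)[C@H](/C=C/C(C)(C)O[Si](CC)(CC)CC)O[Si](CC)(CC)CC | intermediate
14 | lithium (4R,5S,6R,7S,8E)-5-ethenyl-6,10-dimethyl-7,10-bis(triethylsilyloxy)undec-8-en-2-yn-4-olate | [Li+].CC#C[C@H]([O-])[C@@H](C=C)[C@@H](C)[C@H](/C=C/C(C)(C)O[Si](CC)(CC)CC)O[Si](CC)(CC)CC | intermediate
15 | (4R,5S,6R,7S,8E)-4-(tert-butyldimethylsilyloxy)-5-ethenyl-6,10-dimethyl-7,10-bis(triethylsilyloxy)undec-8-en-2-yne (dictyol locants 6R,7S,11R,12S) | CC#C[C@H](O[Si](C)(C)C(C)(C)C)[C@@H](C=C)[C@@H](C)[C@H](/C=C/C(C)(C)O[Si](CC)(CC)CC)O[Si](CC)(CC)CC | intermediate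
16 | 2-chlorobuta-1,3-diene (chloroprene) | C=CC(Cl)=C | starting material
17 | B-alkyl-9-BBN from 15 (boron on C9) | CC#C[C@H](O[Si](C)(C)C(C)(C)C)[C@@H](CCB1C2CCCC1CCC2)[C@@H](C)[C@H](/C=C/C(C)(C)O[Si](CC)(CC)CC)O[Si](CC)(CC)CC | intermediate
18 | (4R,5S,6R,7S,8E)-4-(tert-butyldimethylsilyloxy)-6,10-dimethyl-5-(3-methylidenepent-4-en-1-yl)-7,10-bis(triethylsilyloxy)undec-8-en-2-yne | CC#C[C@H](O[Si](C)(C)C(C)(C)C)[C@@H](CCC(=C)C=C)[C@@H](C)[C@H](/C=C/C(C)(C)O[Si](CC)(CC)CC)O[Si](CC)(CC)CC | intermediate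
19 | bicyclic enone: 3-oxo, C4=C5, 10-methylidene, 1α-H, 6β-OTBS, 7β side chain (11R,12S,13E) with 12-OTES and 15-OTES | C=C1CC[C@@H]([C@@H](C)[C@H](/C=C/C(C)(C)O[Si](CC)(CC)CC)O[Si](CC)(CC)CC)[C@@H](O[Si](C)(C)C(C)(C)C)C2=C(C)C(=O)C[C@@H]12 | intermediate
20 | bicyclic enone 12,15-diol (6β-OTBS) | C=C1CC[C@@H]([C@@H](C)[C@H](/C=C/C(C)(C)O)O)[C@@H](O[Si](C)(C)C(C)(C)C)C2=C(C)C(=O)C[C@@H]12 | intermediate
21 | bicyclic enone 12-acetate (15-OH, 6β-OTBS) | C=C1CC[C@@H]([C@@H](C)[C@H](/C=C/C(C)(C)O)OC(C)=O)[C@@H](O[Si](C)(C)C(C)(C)C)C2=C(C)C(=O)C[C@@H]12 | intermediate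
22 | 9α-hydroxy bicyclic enone (12-OAc, 15-OH, 6β-OTBS) | C=C1[C@H](O)C[C@@H]([C@@H](C)[C@H](/C=C/C(C)(C)O)OC(C)=O)[C@@H](O[Si](C)(C)C(C)(C)C)C2=C(C)C(=O)C[C@@H]12 | intermediate
23 | C3 tosylhydrazone of 22 | C=C1[C@H](O)C[C@@H]([C@@H](C)[C@H](/C=C/C(C)(C)O)OC(C)=O)[C@@H](O[Si](C)(C)C(C)(C)C)C2=C(C)C(=NNS(=O)(=O)c3ccc(C)cc3)C[C@@H]12 | intermediate
24 | N-catecholboryl allylic tosylhydrazine (3β-N, 3α-H) | C=C1[C@H](O)C[C@@H]([C@@H](C)[C@H](/C=C/C(C)(C)O)OC(C)=O)[C@@H](O[Si](C)(C)C(C)(C)C)C2=C(C)[C@@H](N(NS(=O)(=O)c3ccc(C)cc3)B3Oc4ccccc4O3)C[C@@H]12 | intermediate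
25 | 3β-allylic diazene | C=C1[C@H](O)C[C@@H]([C@@H](C)[C@H](/C=C/C(C)(C)O)OC(C)=O)[C@@H](O[Si](C)(C)C(C)(C)C)C2=C(C)[C@@H](N=N)C[C@@H]12 | intermediate
26 | 6-O-TBS ether of the target (C3=C4, 1α-H, 5β-H, 9α-OH, 12-OAc, 15-OH) | C=C1[C@H](O)C[C@@H]([C@@H](C)[C@H](/C=C/C(C)(C)O)OC(C)=O)[C@@H](O[Si](C)(C)C(C)(C)C)[C@@H]2C(C)=CC[C@@H]12 | intermediate
27 | target, (1R,5S,6R,7S,9R,11R,12S,13E)-12-acetoxy-6β,9α,15-trihydroxy hydroazulene diterpenoid CNP0213969.2 | C=C1[C@H](O)C[C@@H]([C@@H](C)[C@H](/C=C/C(C)(C)O)OC(C)=O)[C@@H](O)[C@@H]2C(C)=CC[C@@H]12 | target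

**Totals**
Total step count: 14. Longest linear sequence: 14 steps (1 or 2 → 27); all other inputs are commercial.

**Three steps most likely to fail, with fallbacks**

Step 8 (the [2+2+1] closure). Closing a seven-membered ring across a five-atom tether with the vinyl arm of a 2-substituted diene is unprecedented, and C1 may form with H-1 β. Fallback, setting out from 15 and returning at 19: hydroborate 15 as in step 7 and couple the borane 17 with but-2-yne-1,4-diyl bis(methyl carbonate) (Pd(PPh3)4, THF, 50 °C, excess electrophile; SN2′ oxidative addition on zerovalent palladium) to give the 1,1-disubstituted allenyne carbonate F1. The rhodium-catalysed allenic Pauson–Khand reaction ([RhCl(CO)2]2, CO, toluene, 90 °C) engages the terminal allene double bond and is the best-precedented [2+2+1] route to bicyclo[5.3.0] systems; it gives the cross-conjugated dienone carbonate F2 (C4=C5 and C1=C10). Tsuji–Mandai formate hydrogenolysis (Pd(OAc)2, PBu3, HCO2H, Et3N, THF) then delivers hydride to C1 of the π-allyl from the face opposite the 6β-silyloxy group and leaves the C10 methylidene, which is 19. In this variant C1 is set by hydride delivery, not by the cycloaddition.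

Step 11 (Riley oxidation). Oxygen may enter on the β-face of C9, or the reaction may be unselective between faces. Fallback, setting out from 21 and returning at 22: take the oxidation through to the ketone (SeO2, t-BuOOH, then MnO2 on the crude carbinol mixture) to give the exo-methylene ketone F3, then reduce under Luche conditions (NaBH4, CeCl3·7H2O, MeOH, −78 °C; the unhindered α-methylene ketone should react before the fully substituted cyclopentenone). Hydride enters from the face that SeO2 oxygenates, so the carbinol configuration is the opposite of that from direct oxidation and converges on 22.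

Step 13 (reductive transposition). If hydride adds to the hydrazone from the β-face, H-5 arrives α and the ring fusion is cis. Fallback, setting out from 22 and returning at 27: silylate the C9 carbinol (TESCl, imidazole, CH2Cl2) to the 9-O-TES enone F4 and reduce the ketone (NaBH4, CeCl3·7H2O, MeOH) to the 3α-allylic alcohol F5. Myers reductive transposition (2-nitrobenzenesulfonyl hydrazide, PPh3, DEAD, THF, −30 °C → rt) then proceeds by Mitsunobu inversion to the N-allyl sulfonylhydrazine F6, loss of sulfinic acid to the 3β-diazene F7, and retro-ene delivery of hydrogen to C5β, giving the bis-silyl ether F8. HF·pyridine removes both silyl groups to give 27. In this sequence hydrogen ends on the face from which hydride attacked C3, the opposite outcome to step 13.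

**Further compounds**

F1 | step 8 | allenyne carbonate: 18 with the diene replaced by a C10(CH2OCO2Me)=C1=C2H2 allene | CC#C[C@H](O[Si](C)(C)C(C)(C)C)[C@@H](CCC(COC(=O)OC)=C=C)[C@@H](C)[C@H](/C=C/C(C)(C)O[Si](CC)(CC)CC)O[Si](CC)(CC)CC
F2 | step 8 | dienone carbonate: 3-oxo, C4=C5, C1=C10, C10–CH2OCO2Me, 6β-OTBS, 12,15-di-OTES | COC(=O)OCC1=C2CC(=O)C(C)=C2[C@H](O[Si](C)(C)C(C)(C)C)[C@H]([C@@H](C)[C@H](/C=C/C(C)(C)O[Si](CC)(CC)CC)O[Si](CC)(CC)CC)CC1
F3 | step 11 | exo-methylene ketone: 9-oxo analogue of 22 | C=C1C(=O)C[C@@H]([C@@H](C)[C@H](/C=C/C(C)(C)O)OC(C)=O)[C@@H](O[Si](C)(C)C(C)(C)C)C2=C(C)C(=O)C[C@@H]12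
F4 | step 13 | 9-O-TES enone: 9-O-triethylsilyl ether of 22 | C=C1[C@H](O[Si](CC)(CC)CC)C[C@@H]([C@@H](C)[C@H](/C=C/C(C)(C)O)OC(C)=O)[C@@H](O[Si](C)(C)C(C)(C)C)C2=C(C)C(=O)C[C@@H]12
F5 | step 13 | 3α-allylic alcohol from F4 | C=C1[C@H](O[Si](CC)(CC)CC)C[C@@H]([C@@H](C)[C@H](/C=C/C(C)(C)O)OC(C)=O)[C@@H](O[Si](C)(C)C(C)(C)C)C2=C(C)[C@H](O)C[C@@H]12
F6 | step 13 | N-allyl sulfonylhydrazine: 3β-N(NH2)SO2(2-nitrophenyl) | C=C1[C@H](O[Si](CC)(CC)CC)C[C@@H]([C@@H](C)[C@H](/C=C/C(C)(C)O)OC(C)=O)[C@@H](O[Si](C)(C)C(C)(C)C)C2=C(C)[C@@H](N(N)S(=O)(=O)c3ccccc3[N+](=O)[O-])C[C@@H]12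
F7 | step 13 | 3β-diazene (9-OTES, 6-OTBS) | C=C1[C@H](O[Si](CC)(CC)CC)C[C@@H]([C@@H](C)[C@H](/C=C/C(C)(C)O)OC(C)=O)[C@@H](O[Si](C)(C)C(C)(C)C)C2=C(C)[C@@H](N=N)C[C@@H]12
F8 | step 13 | bis-silyl ether: 9-O-TES, 6-O-TBS ether of the target | C=C1[C@H](O[Si](CC)(CC)CC)C[C@@H]([C@@H](C)[C@H](/C=C/C(C)(C)O)OC(C)=O)[C@@H](O[Si](C)(C)C(C)(C)C)[C@@H]2C(C)=CC[C@@H]12
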